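all flasks: Q 0.97 M
- Thursday's: L 1.07 M; temperature 110 °C; the very flask that is asked about, followed so far
- Tuesday's: L 0.72 M; temperature 105 °C; run made earlier
- flask: L 1.07 M; temperature 110 °C; time 2.0 h

| run | time / min | G / % | Q / % |
|---|---|---|---|
| Thursday's | 5.00 | 30 | 55 |
| Thursday's | 15.0 | 38 | 47 |
| Thursday's | 25.0 | 35 | 48 |
| Thursday's | 40.0 | 28 | 51 |
| Thursday's | 60.0 | 29 | 59 |
| Thursday's | 80.0 | 23 | 56 |
| Thursday's | 90.0 | 22 | 63 |
| Tuesday's | 1.50 | 10 | 84 |
| Tuesday's | 3.00 | 14 | 82 |
| Tuesday's | 5.00 | 20 | 71 |
| Tuesday's | 6.00 | 25 | 65 |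
| Tuesday's | 8.00 | 22 | 67 |
| Tuesday's | 10.0 | 31 | 60 |
| Tuesday's | 12.0 | 31 | 61 |

(scatter of a reading: 2 percentage points)

- ochre: at 2.0 h take out 90% of the G then present, then wait 1.0 h
- grey: change nothing and wait 1.0 h more
- red: at 2.0 h raise the temperature by 20 K, then wait 1.0 h
- teal: at 2.0 h add L, 50.0% of the amount charged, then wait 1.0 h

- what is taken out of G is counted as made
- additions bring no volume worth counting
- a reading of Q is of its free form alone

- G, in percent of the Q first charged, at 2.0 h
- the remedy with the largest gain of G, or "none" below 2 percentage points (ochre / grey / red / teal / none)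
- G present, with what was taken out counted in, in percent of the Q first charged, after ochre
- G present, with what was taken out counted in, in percent of the Q first charged, after red

- Thursday's flask cannot be a one-way conversion of Q into G: G reads 38% at 15.0 min but less, 22%, at 90.0 min, while Q climbs from 47% to 63%.
- I write the balance of Q, charged in a smaller amount than L: Q, G and an unseen gap must sum to the charge. In Thursday's flask the gap reads 15.0% at 5.00 min and averages 16.6%.
- Thursday's G opens at an average 0.0600 min⁻¹ of the charge over the first 5.00 min, and its knee is the reading at 15.0 min, where Q is still more than G, so the curves do not cross there.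
- Past the knee I follow G over free Q, a bound-to-free ratio, which in Thursday's flask reads 0.549 at 40.0 min and 0.349 at 90.0 min. Its logarithm falls by 0.00905 min⁻¹: this is the slide, the steady fall of the logarithm of G over free Q, read with a scatter of 2 percentage points on each reading.
- The slide takes 110 min to change that ratio by a factor e, longer than the 15.0 min of the rise, so past the knee I extend it as a steady drift read from the readings.
- Carried to 2.0 h, the slide gives a ratio of 0.266, and with the gap held, my G is 17.5%.
- The forecast gives 17%, a little less than mine, with 22% after ochre, 5% after red, and teal as best: “Teal narrowly beats ochre, though this is uncertain.”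
- Thursday's flask gives 18.1%; teal gains 5.9 points, ochre reaches 18.9% and red 2.90%.

    Q + L ⇌ G (K = 13.0 M⁻¹, k = 0.160 M⁻¹ min⁻¹, Ea = 73.0 kJ mol⁻¹, ΔH = −36.0 kJ mol⁻¹)
    Q + L ⇌ J (K = 14.0 M⁻¹, k = 0.0700 M⁻¹ min⁻¹, Ea = 80.0 kJ mol⁻¹, ΔH = −43.0 kJ mol⁻¹)
    L → Z (k = 0.130 min⁻¹, Ea = 103 kJ mol⁻¹)
    (constants at 110 °C)

- At 120 min Thursday's flask holds 0.999% of its L. Run on from its ratio for 1.0 h with J held at 15.4%, the slide gives a change of −6.6 points, and grey gives −5.2 points. Run back from 0.349 to the neighbour read at 50 min, the slide gives a ratio of 0.501, and that neighbour holds 28.6% of G on 54.4% of Q, a ratio of 0.526.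

The earlier runs and the new flask are calculated for an exercise; noise was put on by code.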